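**Plan** (flavanone numbering; ring B atoms primed)
Retrosynthesis: the two phenolic silyl ethers are removed first, then the C5'–prenyl bond is cut (back to an aryl bromide), then the C2–C3 bond of ring C (back to an achiral aryl benzyl ether carrying an enol acetate), and last the O1–C2 ether bond, leaving a ring A acetophenone and a ring B benzyl alcohol.
Forward: ring A and ring B are joined through O1–C2 by Mitsunobu etherification, the methyl ketone is turned into its enol acetate, ring C is closed by forming C2–C3, and prenylation and desilylation complete the molecule.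
Enabling feature: C2 lies between O1 and the para-methoxy-bearing ring B, so in the open-chain ether its C–H can be removed as hydride to give an oxocarbenium ion, which C3 (the terminal carbon of the ring A enol acetate) attacks.
Stereochemistry: the only stereocentre, C2 (S), is created in that ring closure under control of a chiral phosphate counter-anion; the two later steps are neutral or buffered and should leave it untouched.

Key step: step 7

Assumption: the sense of induction of a chiral phosphate in step 7 cannot be predicted with confidence. (R)-TRIP, (R)-3,3'-bis(2,4,6-triisopropylphenyl)-1,1'-binaphthyl-2,2'-diyl hydrogen phosphate, is written throughout; its antipode would be used if screening shows that it favours the (2S) product.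

**Route**

Step 1
Reactants: 1 2',4'-dihydroxyacetophenone
Product: 2 1-[2-hydroxy-4-(triisopropylsilyloxy)phenyl]ethanone
Conditions: TIPSCl, imidazole, CH2Cl2, 0 °C → rt
Reagents that add atoms: triisopropylsilyl chloride, CC(C)[Si](Cl)(C(C)C)C(C)C
Why: The 2-OH is held in a hydrogen bond to the ketone, so phenol O-silylation should take place only at the free 4-OH.

Step 2
Reactants: 3 3-bromo-4,5-dihydroxybenzaldehyde
Product: 4 3-bromo-5-hydroxy-4-methoxybenzaldehyde
Conditions: MeI (1 equiv), Li2CO3, DMF, 40 °C
Reagents that add atoms: iodomethane, CI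
Why: The 4-OH, para to the aldehyde and ortho to bromine, is the more acidic phenol, so a weak base should form only its phenoxide and the Williamson O-methylation should be regioselective.

Step 3
Reactants: 4 3-bromo-5-hydroxy-4-methoxybenzaldehyde
Product: 5 3-bromo-4-methoxy-5-(triisopropylsilyloxy)benzaldehyde
Conditions: TIPSCl, imidazole, DMF, rt
Reagents that add atoms: triisopropylsilyl chloride, CC(C)[Si](Cl)(C(C)C)C(C)C
Why: Silylation of the one remaining phenol gives an ether expected to survive hydride, strong amide base, DDQ and hot neutral palladium catalysis.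

Step 4
Reactants: 5 3-bromo-4-methoxy-5-(triisopropylsilyloxy)benzaldehyde
Product: 6 [3-bromo-4-methoxy-5-(triisopropylsilyloxy)phenyl]methanol
Conditions: NaBH4, MeOH/THF, 0 °C
Reagents that add atoms: none
Why: Borohydride reduction of an aryl aldehyde is chemoselective and should leave the aryl bromide and the aryl silyl ether untouched.

Step 5
Reactants: 2 1-[2-hydroxy-4-(triisopropylsilyloxy)phenyl]ethanone; 6 [3-bromo-4-methoxy-5-(triisopropylsilyloxy)phenyl]methanol
Product: 7 1-[2-[[3-bromo-4-methoxy-5-(triisopropylsilyloxy)phenyl]methoxy]-4-(triisopropylsilyloxy)phenyl]ethanone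
Conditions: PPh3, DIAD, THF, 0 °C → rt
Reagents that add atoms: none
Why: In this Mitsunobu etherification the primary benzylic alcohol is activated as its oxyphosphonium ion and displaced by the sufficiently acidic phenol under neutral conditions that spare both aryl silyl ethers.

Step 6
Reactants: 7 1-[2-[[3-bromo-4-methoxy-5-(triisopropylsilyloxy)phenyl]methoxy]-4-(triisopropylsilyloxy)phenyl]ethanone
Product: 9 1-[2-[[3-bromo-4-methoxy-5-(triisopropylsilyloxy)phenyl]methoxy]-4-(triisopropylsilyloxy)phenyl]ethenyl acetate, via potassium enolate 8 (not isolated)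
Conditions: KN(SiMe3)2, THF, −78 °C; then Ac2O, −78 → 0 °C
Reagents that add atoms: acetic anhydride, CC(=O)OC(C)=O
Why: The methyl group is the only enolisable position, and O-acylation of the dissociated potassium enolate by the hard electrophile acetic anhydride should give the enol acetate rather than the 1,3-diketone.

Step 7
Reactants: 9 1-[2-[[3-bromo-4-methoxy-5-(triisopropylsilyloxy)phenyl]methoxy]-4-(triisopropylsilyloxy)phenyl]ethenyl acetate
Product: 11 (2S)-2-[3-bromo-4-methoxy-5-(triisopropylsilyloxy)phenyl]-7-(triisopropylsilyloxy)chroman-4-one, via oxocarbenium ion 10 (not isolated)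
Conditions: DDQ (1.5 equiv), (R)-TRIP (10 mol%), 4 Å MS, CH2Cl2, −30 °C → rt
Reagents that add atoms: none
Why: Proposed new method: DDQ, activated by hydrogen bonding to the chiral phosphoric acid, should abstract hydride from the only doubly activated C–H of 9 (the OCH2 flanked by O1 and ring B) to give the (E)-oxocarbenium ion 10 as a contact ion pair with the chiral phosphate; C3, the terminal carbon of the enol acetate, then attacks C2, and the resulting O-acetyl oxocarbenium ion passes its acetyl group to the hydroquinone, releasing the ketone and the acid. The closest known reaction types are the DDQ-mediated oxidative cyclisation of benzylic and allylic alkyl ethers onto enol acetates to give tetrahydropyran-4-ones, chiral phosphate-paired additions to oxocarbenium and benzopyrylium ions, and chiral-anion phase-transfer oxidative C–H cyclisations with oxoammonium salts; what is new is the O-aryl oxocarbenium ion and the enantioselective course. Ring C closes in a 6-(enolendo)-endo-trig mode through a chair-like transition state with ring B pseudo-equatorial. The C2 stereocentre is set by the phosphate anion, which shields one face of the planar cation. Chemoselectivity rests on bromine standing in for the prenyl group so that no other benzylic or allylic C–H is present, on the inertness of enol acetates and aryl silyl ethers to DDQ, and on the product being an electron-poor vinylogous ester that resists a second hydride abstraction, while the tether allows only six-membered closure. The racemic pathway through the hydroquinone-anion pair is the main threat to enantiopurity and should be held back by low temperature, a weakly polar medium and the slow uncatalysed oxidation of the weakly donating ring B.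

Step 8
Reactants: 11 (2S)-2-[3-bromo-4-methoxy-5-(triisopropylsilyloxy)phenyl]-7-(triisopropylsilyloxy)chroman-4-one; 12 tributyl(3-methylbut-2-enyl)stannane
Product: 13 (2S)-2-[4-methoxy-3-(3-methylbut-2-enyl)-5-(triisopropylsilyloxy)phenyl]-7-(triisopropylsilyloxy)chroman-4-one
Conditions: Pd(PPh3)4 (cat.), degassed DMF, 90 °C
Reagents that add atoms: none
Why: In this Stille cross-coupling, zerovalent palladium inserts into the aryl C–Br bond, the prenyl group is transferred from tin through its primary carbon and reductive elimination gives the linear prenyl arene under neutral, fluoride-free conditions that should not disturb C2 or the silyl ethers.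

Step 9
Reactants: 13 (2S)-2-[4-methoxy-3-(3-methylbut-2-enyl)-5-(triisopropylsilyloxy)phenyl]-7-(triisopropylsilyloxy)chroman-4-one
Product: 14 erylatissin C, (2S)-7-hydroxy-2-[3-hydroxy-4-methoxy-5-(3-methylbut-2-enyl)phenyl]chroman-4-one
Conditions: Bu4NF, AcOH (1:1), THF, 0 °C
Reagents that add atoms: none
Why: Fluoride-mediated desilylation cleaves both aryl Si–O bonds, and the acetic acid buffer keeps phenoxide and enolate concentrations low so that the flavanone should neither open by retro-oxa-Michael reaction nor racemise.

**Compound list**

1 | 2',4'-dihydroxyacetophenone | CC(=O)c1ccc(O)cc1O | starting material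
2 | 1-[2-hydroxy-4-(triisopropylsilyloxy)phenyl]ethanone | CC(=O)c1ccc(O[Si](C(C)C)(C(C)C)C(C)C)cc1O | intermediate
3 | 3-bromo-4,5-dihydroxybenzaldehyde | O=Cc1cc(O)c(O)c(Br)c1 | starting material
4 | 3-bromo-5-hydroxy-4-methoxybenzaldehyde | COc1c(O)cc(C=O)cc1Br | intermediate
5 | 3-bromo-4-methoxy-5-(triisopropylsilyloxy)benzaldehyde | COc1c(O[Si](C(C)C)(C(C)C)C(C)C)cc(C=O)cc1Br | intermediate
6 | [3-bromo-4-methoxy-5-(triisopropylsilyloxy)phenyl]methanol | COc1c(O[Si](C(C)C)(C(C)C)C(C)C)cc(CO)cc1Br | intermediate
7 | 1-[2-[[3-bromo-4-methoxy-5-(triisopropylsilyloxy)phenyl]methoxy]-4-(triisopropylsilyloxy)phenyl]ethanone | CC(=O)c1ccc(O[Si](C(C)C)(C(C)C)C(C)C)cc1OCc1cc(Br)c(OC)c(O[Si](C(C)C)(C(C)C)C(C)C)c1 | intermediate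
8 | potassium enolate of 7 (not isolated) | [K+].C=C([O-])c1ccc(O[Si](C(C)C)(C(C)C)C(C)C)cc1OCc1cc(Br)c(OC)c(O[Si](C(C)C)(C(C)C)C(C)C)c1 | intermediate
9 | 1-[2-[[3-bromo-4-methoxy-5-(triisopropylsilyloxy)phenyl]methoxy]-4-(triisopropylsilyloxy)phenyl]ethenyl acetate | C=C(OC(C)=O)c1ccc(O[Si](C(C)C)(C(C)C)C(C)C)cc1OCc1cc(Br)c(OC)c(O[Si](C(C)C)(C(C)C)C(C)C)c1 | intermediate
10 | (E)-O-aryl oxocarbenium ion formed from 9 by loss of hydride, paired with the chiral phosphate (not isolated) | C=C(OC(C)=O)c1ccc(O[Si](C(C)C)(C(C)C)C(C)C)cc1/[O+]=C/c1cc(Br)c(OC)c(O[Si](C(C)C)(C(C)C)C(C)C)c1 | intermediate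
11 | (2S)-2-[3-bromo-4-methoxy-5-(triisopropylsilyloxy)phenyl]-7-(triisopropylsilyloxy)chroman-4-one | COc1c(O[Si](C(C)C)(C(C)C)C(C)C)cc([C@@H]2CC(=O)c3ccc(O[Si](C(C)C)(C(C)C)C(C)C)cc3O2)cc1Br | intermediate
12 | tributyl(3-methylbut-2-enyl)stannane | CCCC[Sn](CCCC)(CCCC)CC=C(C)C | starting material
13 | (2S)-2-[4-methoxy-3-(3-methylbut-2-enyl)-5-(triisopropylsilyloxy)phenyl]-7-(triisopropylsilyloxy)chroman-4-one | COc1c(O[Si](C(C)C)(C(C)C)C(C)C)cc([C@@H]2CC(=O)c3ccc(O[Si](C(C)C)(C(C)C)C(C)C)cc3O2)cc1CC=C(C)C | intermediate
14 | erylatissin C, (2S)-7-hydroxy-2-[3-hydroxy-4-methoxy-5-(3-methylbut-2-enyl)phenyl]chroman-4-one | COc1c(O)cc([C@@H]2CC(=O)c3ccc(O)cc3O2)cc1CC=C(C)C | target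

**Step count and risks**

Total step count: 9. Longest linear sequence: 8 steps (steps 2 to 9, from 3); ring A is prepared in one step and joins at step 5.

Steps most likely to fail:

1. Step 7 (proposed new method). Hydride abstraction may be slow because the 4-methoxy group of ring B, flanked by bromine and the silyloxy group, is twisted out of conjugation. Ring closure within the achiral hydroquinone-anion pair may outrun exchange for the chiral phosphate and erode the enantiomeric purity. Adventitious water may intercept the cation and cleave the ether. The fallback uses known chemistry and closes ring C at O1–C2 instead of C2–C3; it sets out from 2 and 5 and comes back at 11. C-carboxylation of 2 (LiN(SiMe3)2, 3 equiv, THF, −78 °C; then Boc2O) should give tert-butyl 3-[2-hydroxy-4-(triisopropylsilyloxy)phenyl]-3-oxopropanoate F1. Knoevenagel condensation with 5 (piperidinium acetate, 4 Å MS, toluene, rt) should give tert-butyl 3-[3-bromo-4-methoxy-5-(triisopropylsilyloxy)phenyl]-2-[2-hydroxy-4-(triisopropylsilyloxy)benzoyl]prop-2-enoate F2. A cinchona-derived bifunctional thiourea (quinine or quinidine series chosen for the 2S sense, 10 mol%, toluene, −25 °C) should promote the enantioselective intramolecular oxa-Michael addition to tert-butyl (2S)-2-[3-bromo-4-methoxy-5-(triisopropylsilyloxy)phenyl]-4-oxo-7-(triisopropylsilyloxy)chroman-3-carboxylate F3. TsOH in toluene at 80 °C then removes the tert-butyl ester with decarboxylation to give 11.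

2. Step 8. Transmetalation may occur with allylic transposition, attaching the stannane through its tertiary carbon and giving the 1,1-dimethylallyl isomer. Oxidative addition into the electron-rich, ortho-substituted C–Br bond may be sluggish, and prolonged heating could erode the configuration at C2. The fallback builds the prenyl group by metathesis; it sets out from 11 and comes back at 13. Stille coupling with allyltributylstannane (Pd(PPh3)4, toluene, 100 °C), whose two allyl termini are identical, should give (2S)-2-[4-methoxy-3-(prop-2-enyl)-5-(triisopropylsilyloxy)phenyl]-7-(triisopropylsilyloxy)chroman-4-one F4. Olefin cross-metathesis with excess 2-methyl-2-butene (second-generation Grubbs catalyst [RuCl2(=CHPh)(PCy3)(H2IMes)], CH2Cl2, 40 °C) converts the allyl group into the prenyl group of 13.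

3. Step 5. Activation of the chelated ortho-hydroxy ketone may be slow, so that the electron-rich benzylic oxyphosphonium ion is captured by the reduced azodicarboxylate (N-benzylation) or by the phenol at carbon instead of oxygen. The fallback replaces the redox condensation by SN2 alkylation with a preformed halide; it sets out from 6 and comes back at 7. Appel bromination (CBr4, PPh3, CH2Cl2, 0 °C) should give 1-bromo-5-(bromomethyl)-2-methoxy-3-(triisopropylsilyloxy)benzene F5, and Williamson etherification with 2 (K2CO3, acetone, 50 °C) gives 7.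

**Further compounds**

F1 | step 7 | tert-butyl 3-[2-hydroxy-4-(triisopropylsilyloxy)phenyl]-3-oxopropanoate | CC(C)(C)OC(=O)CC(=O)c1ccc(O[Si](C(C)C)(C(C)C)C(C)C)cc1O
F2 | step 7 | tert-butyl 3-[3-bromo-4-methoxy-5-(triisopropylsilyloxy)phenyl]-2-[2-hydroxy-4-(triisopropylsilyloxy)benzoyl]prop-2-enoate (alkene geometry not fixed) | COc1c(O[Si](C(C)C)(C(C)C)C(C)C)cc(C=C(C(=O)OC(C)(C)C)C(=O)c2ccc(O[Si](C(C)C)(C(C)C)C(C)C)cc2O)cc1Br
F3 | step 7 | tert-butyl (2S)-2-[3-bromo-4-methoxy-5-(triisopropylsilyloxy)phenyl]-4-oxo-7-(triisopropylsilyloxy)chroman-3-carboxylate (C3 epimerisable, configuration not fixed) | COc1c(O[Si](C(C)C)(C(C)C)C(C)C)cc([C@@H]2C(C(=O)OC(C)(C)C)C(=O)c3ccc(O[Si](C(C)C)(C(C)C)C(C)C)cc3O2)cc1Br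
F4 | step 8 | (2S)-2-[4-methoxy-3-(prop-2-enyl)-5-(triisopropylsilyloxy)phenyl]-7-(triisopropylsilyloxy)chroman-4-one | COc1c(O[Si](C(C)C)(C(C)C)C(C)C)cc([C@@H]2CC(=O)c3ccc(O[Si](C(C)C)(C(C)C)C(C)C)cc3O2)cc1CC=C
F5 | step 5 | 1-bromo-5-(bromomethyl)-2-methoxy-3-(triisopropylsilyloxy)benzene | COc1c(O[Si](C(C)C)(C(C)C)C(C)C)cc(CBr)cc1Br
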